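**Retrosynthetic overview**

1. CIML C is a 22-membered lactone (ring A: O–C1…C21) carrying only the C6–C7 oxirane (ring B). It is released from its 5,8-bis-silyl ether 25. Ring B is formed first (step 8), ring A last (step 14).
2. Key disconnection C15–C16 inside ring A: one-pot hydroboration and intramolecular alkyl–alkyl Suzuki–Miyaura coupling of acyclic ester 23 (C15–Br and C16=C17 vinyl), which closes ring A directly at the alkane oxidation level.
3. Enabling feature: the unbranched (CH2)12 strap C9–C20 of ring A. C15 and C16 are unhindered methylenes, seven and five carbons from the nearest stereocentres (C8, C21), so a primary bromide and a primary 9-BBN borane can be the partners and no stereocentre is at stake; the Z-enoate C2=C3 and ring B are carried through untouched.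
4. 23 comes from a Still–Gennari union (C2=C3) of phosphonate 5 (C1–C2 and C16–C22, from (R)-propylene oxide) with aldehyde 22 (C3–C15).
5. 22 comes from 9-bromononanal: D-proline α-aminoxylation (C8), E-enoate, Sharpless epoxidation (C6, C7), reagent-controlled allylboration (C5), ozonolysis.

Key step: step 14

Remark: target numbering is used (C1 lactone carbonyl, C2=C3 Z-alkene, C5 and C8 carbinols, C6–C7 oxirane, C21 O-bearing methine, C22 methyl); TBS = tert-butyldimethylsilyl, Ipc = isopinocampheyl; acid 4 is taken to be a catalogue compound.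

**Route**

Step 1
Reactants: 1 (R)-2-methyloxirane; 2 but-3-en-1-ylmagnesium bromide
Product: 3 (2R)-hept-6-en-2-ol
Conditions: CuI (10 mol %), THF, −30 → 0 °C; aq. NH4Cl
Reagents that add atoms: none
Why: Copper-catalysed SN2 opening of the terminal epoxide by the Grignard reagent occurs at the unsubstituted CH2, so the purchased stereocentre (C21, R) is carried over unchanged.

Step 2
Reactants: 3 (2R)-hept-6-en-2-ol; 4 [bis(2,2,2-trifluoroethoxy)phosphoryl]acetic acid
Product: 5 (2R)-hept-6-en-2-yl [bis(2,2,2-trifluoroethoxy)phosphoryl]acetate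
Conditions: DCC, DMAP (cat.), CH2Cl2, 0 °C → rt
Reagents that add atoms: none
Why: Steglich esterification (carbodiimide activation, DMAP acyl transfer) acylates the secondary alcohol without breaking its C–O bond, so C21 keeps its configuration.

Step 3
Reactants: 6 9-bromononan-1-ol
Product: 7 9-bromononanal
Conditions: TEMPO (10 mol %), PhI(OAc)2, CH2Cl2, rt
Reagents that add atoms: none
Why: TEMPO/oxoammonium oxidation of the primary alcohol stops at the aldehyde and leaves the primary bromide alone.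

Step 4
Reactants: 7 9-bromononanal; 8 triethyl phosphonoacetate
Product: 10 ethyl (2E,4S)-11-bromo-4-[(phenylamino)oxy]undec-2-enoate, via α-aminoxy aldehyde 9 (not isolated)
Conditions: D-proline (25 mol %), PhNO, DMSO, rt; then 8, LiCl, DBU, MeCN, 0 °C
Reagents that add atoms: nitrosobenzene O=Nc1ccccc1
Why: Proline-catalysed α-aminoxylation (enamine attack on the oxygen of nitrosobenzene, directed by the carboxylic acid) sets C8, D-proline giving the (S)-α-oxy aldehyde as the mirror image of the L-proline outcome, and the labile aldehyde 9 is trapped in the same flask by an E-selective Horner–Wadsworth–Emmons olefination under Masamune–Roush conditions.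

Step 5
Reactants: 10 ethyl (2E,4S)-11-bromo-4-[(phenylamino)oxy]undec-2-enoate
Product: 11 ethyl (2E,4S)-11-bromo-4-hydroxyundec-2-enoate
Conditions: Cu(OAc)2 (30 mol %), EtOH, rt
Reagents that add atoms: none
Why: Copper-catalysed N–O bond cleavage of the O-alkyl-N-arylhydroxylamine frees the γ-hydroxyl group without touching the stereocentre or the enoate.

Step 6
Reactants: 11 ethyl (2E,4S)-11-bromo-4-hydroxyundec-2-enoate
Product: 12 ethyl (2E,4S)-11-bromo-4-(TBSO)undec-2-enoate
Conditions: TBSOTf, 2,6-lutidine, CH2Cl2, −78 °C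
Reagents that add atoms: tert-butyldimethylsilyl trifluoromethanesulfonate CC(C)(C)[Si](C)(C)OS(=O)(=O)C(F)(F)F
Why: Silyl triflate silylation of the secondary alcohol under 2,6-lutidine buffering is fast at low temperature and avoids nucleophiles that could displace the bromide.

Step 7
Reactants: 12 ethyl (2E,4S)-11-bromo-4-(TBSO)undec-2-enoate
Product: 13 (2E,4S)-11-bromo-4-(TBSO)undec-2-en-1-ol
Conditions: i-Bu2AlH, CH2Cl2, −78 °C; aq. potassium sodium tartrate
Reagents that add atoms: none
Why: i-Bu2AlH reduces the conjugated ester by 1,2-hydride delivery to the E-allylic alcohol without touching the bromide or the silyl ether.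

Step 8
Reactants: 13 (2E,4S)-11-bromo-4-(TBSO)undec-2-en-1-ol
Product: 14 [(2R,3S)-3-[(1S)-8-bromo-1-(TBSO)octyl]oxiran-2-yl]methanol
Conditions: Ti(OiPr)4 (10 mol %), D-(−)-diethyl tartrate (12 mol %), t-BuOOH, 4 Å MS, CH2Cl2, −20 °C
Reagents that add atoms: tert-butyl hydroperoxide CC(C)(C)OO
Why: Sharpless asymmetric epoxidation: the titanium–D-(−)-tartrate complex delivers oxygen to the face of the E-allylic alcohol that gives the (2R)-epoxy alcohol (reagent control over the allylic C8 silyloxy group), and the E geometry fixes the trans relationship of C6 and C7.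

Step 9
Reactants: 14 [(2R,3S)-3-[(1S)-8-bromo-1-(TBSO)octyl]oxiran-2-yl]methanol
Product: 15 (2S,3S)-3-[(1S)-8-bromo-1-(TBSO)octyl]oxirane-2-carbaldehyde
Conditions: TEMPO (10 mol %), PhI(OAc)2, CH2Cl2, rt
Reagents that add atoms: none
Why: TEMPO/oxoammonium oxidation converts the primary epoxy alcohol into the epoxy aldehyde under nearly neutral conditions that should not epimerise C6.

Step 10
Reactants: 15 (2S,3S)-3-[(1S)-8-bromo-1-(TBSO)octyl]oxirane-2-carbaldehyde; 16 allylmagnesium bromide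
Product: 19 (1S)-1-[(2R,3S)-3-[(1S)-8-bromo-1-(TBSO)octyl]oxiran-2-yl]but-3-en-1-ol, via allylborane 17 (not isolated), via borinate ester 18 (not isolated)
Conditions: (−)-Ipc2BOMe, 16, Et2O, −78 °C → rt; then 15, −78 °C; pH 7 buffer, H2O2, MeOH, 0 °C
Reagents that add atoms: none
Why: Asymmetric allylboration through a chair Zimmerman–Traxler transition state: the reagent derived from (+)-α-pinene adds allyl to the Si face of the aldehyde (the sense in which it converts benzaldehyde into (S)-1-phenylbut-3-en-1-ol), setting C5 as S, threo to the oxirane, by reagent control against the modest Felkin–Anh preference of the epoxy aldehyde.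

Step 11
Reactants: 19 (1S)-1-[(2R,3S)-3-[(1S)-8-bromo-1-(TBSO)octyl]oxiran-2-yl]but-3-en-1-ol
Product: 20 (2S,3S)-2-[(1S)-8-bromo-1-(TBSO)octyl]-3-[(1S)-1-(TBSO)but-3-en-1-yl]oxirane
Conditions: TBSOTf, 2,6-lutidine, CH2Cl2, −78 → 0 °C
Reagents that add atoms: tert-butyldimethylsilyl trifluoromethanesulfonate CC(C)(C)[Si](C)(C)OS(=O)(=O)C(F)(F)F
Why: Silyl triflate silylation protects the C5 hydroxyl under buffered low-temperature conditions that should leave the adjacent oxirane closed.

Step 12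
Reactants: 20 (2S,3S)-2-[(1S)-8-bromo-1-(TBSO)octyl]-3-[(1S)-1-(TBSO)but-3-en-1-yl]oxirane
Product: 22 (3S)-3-[(2S,3S)-3-[(1S)-8-bromo-1-(TBSO)octyl]oxiran-2-yl]-3-(TBSO)propanal, via secondary ozonide 21 (not isolated)
Conditions: O3, CH2Cl2, −78 °C; then PPh3, −78 °C → rt
Reagents that add atoms: ozone [O-][O+]=O
Why: Ozonolysis (1,3-dipolar cycloaddition of ozone to the only alkene, then reduction of ozonide 21 by PPh3) gives the C3 aldehyde without touching the oxirane, the silyl ethers or the bromide.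

Step 13
Reactants: 22 (3S)-3-[(2S,3S)-3-[(1S)-8-bromo-1-(TBSO)octyl]oxiran-2-yl]-3-(TBSO)propanal; 5 (2R)-hept-6-en-2-yl [bis(2,2,2-trifluoroethoxy)phosphoryl]acetate
Product: 23 (2R)-hept-6-en-2-yl (2Z,5S)-5-[(2S,3S)-3-[(1S)-8-bromo-1-(TBSO)octyl]oxiran-2-yl]-5-(TBSO)pent-2-enoate
Conditions: 5, KN(SiMe3)2, 18-crown-6, THF, −78 °C; then 22, −78 °C
Reagents that add atoms: none
Why: Still–Gennari modification of the Horner–Wadsworth–Emmons reaction: the electron-poor bis(trifluoroethyl) phosphonate with a dissociated potassium counter-ion eliminates faster than its adducts equilibrate, so the kinetic Z-enoate (C2=C3) should form, uniting C1–C2/C16–C22 with C3–C15.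

Step 14
Reactants: 23 (2R)-hept-6-en-2-yl (2Z,5S)-5-[(2S,3S)-3-[(1S)-8-bromo-1-(TBSO)octyl]oxiran-2-yl]-5-(TBSO)pent-2-enoate
Product: 25 (1S,2S,4Z,8R,21S,22S)-2,21-bis(TBSO)-8-methyl-7,23-dioxabicyclo[20.1.0]tricos-4-en-6-one, via B-alkyl-9-BBN borane 24 (not isolated)
Conditions: 9-BBN-H (1.1 equiv), THF, 0 °C → rt; then syringe-pump addition to Pd(OAc)2 (10 mol %), PCy3 (20 mol %), K3PO4·H2O (3 equiv), degassed THF, rt, 1 mM
Reagents that add atoms: none
Why: Proposed new method: 9-BBN-H adds anti-Markovnikov to the only terminal alkene (C16=C17; the Z-enoate, the oxirane and the primary bromide are inert to it at room temperature), and the primary alkylborane 24 is then coupled with the C15 bromide of the same molecule through SN2-type oxidative addition of C15–Br to zerovalent palladium carrying PCy3, hydroxide-assisted transmetalation of the C16–boron bond and sp3–sp3 reductive elimination from divalent palladium. The closest known reaction type is the intermolecular room-temperature Suzuki–Miyaura coupling of primary alkyl bromides with B-alkyl-9-BBN reagents under these same Pd(OAc)2/PCy3/K3PO4·H2O conditions, together with macrocyclising B-alkyl Suzuki couplings onto alkenyl iodides; new is only the ring closure between two sp3 carbons of an ester-linked chain. The single ring closed is ring A, the 22-membered lactone, by end-to-end macrocyclisation at two unhindered CH2 termini in the middle of the C9–C20 strap, a ring size at which strain is negligible and Baldwin-type constraints do not apply. No stereocentre is formed, and the five existing ones (C5, C6, C7, C8, C21) and the Z-alkene lie at least five bonds from the reacting carbons and should not be touched by the mild phosphate base. The step needs cyclisation to win over β-hydride elimination and over oligomerisation: the bulky, electron-rich PCy3 is known to hold primary alkylpalladium bromides long enough for transmetalation at room temperature, slow addition of 24 to the catalyst at about 1 mM suppresses intermolecular coupling, and the Z-enoate, the trans-oxirane and the two silyl ethers act as turn elements. Because the bond is made directly at the alkane oxidation level, no later reduction has to distinguish a C15=C16 alkene from the conjugated C2=C3 alkene.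

Step 15
Reactants: 25 (1S,2S,4Z,8R,21S,22S)-2,21-bis(TBSO)-8-methyl-7,23-dioxabicyclo[20.1.0]tricos-4-en-6-one
Product: 26 CIML C
Conditions: HF·pyridine, pyridine, THF, 0 °C → rt
Reagents that add atoms: none
Why: Fluoride-induced Si–O cleavage of both secondary silyl ethers under pyridine-buffered conditions should spare the oxirane and avoid acyl migration of the lactone to the freed C5 hydroxyl.

**Compound list**

1 | (R)-2-methyloxirane | C[C@@H]1CO1 | starting material
2 | but-3-en-1-ylmagnesium bromide | C=CCC[Mg]Br | starting material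
3 | (2R)-hept-6-en-2-ol | C[C@@H](O)CCCC=C | intermediate
4 | [bis(2,2,2-trifluoroethoxy)phosphoryl]acetic acid | OC(=O)CP(=O)(OCC(F)(F)F)OCC(F)(F)F | starting material
5 | (2R)-hept-6-en-2-yl [bis(2,2,2-trifluoroethoxy)phosphoryl]acetate | C[C@@H](OC(=O)CP(=O)(OCC(F)(F)F)OCC(F)(F)F)CCCC=C | intermediate
6 | 9-bromononan-1-ol | OCCCCCCCCCBr | starting material
7 | 9-bromononanal | O=CCCCCCCCCBr | intermediate
8 | triethyl phosphonoacetate | CCOC(=O)CP(=O)(OCC)OCC | starting material
9 | (2S)-9-bromo-2-[(phenylamino)oxy]nonanal | O=C[C@@H](ONc1ccccc1)CCCCCCCBr | intermediate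
10 | ethyl (2E,4S)-11-bromo-4-[(phenylamino)oxy]undec-2-enoate | CCOC(=O)/C=C/[C@@H](ONc1ccccc1)CCCCCCCBr | intermediate
11 | ethyl (2E,4S)-11-bromo-4-hydroxyundec-2-enoate | CCOC(=O)/C=C/[C@@H](O)CCCCCCCBr | intermediate
12 | ethyl (2E,4S)-11-bromo-4-(TBSO)undec-2-enoate | CCOC(=O)/C=C/[C@@H](O[Si](C)(C)C(C)(C)C)CCCCCCCBr | intermediate
13 | (2E,4S)-11-bromo-4-(TBSO)undec-2-en-1-ol | OC/C=C/[C@@H](O[Si](C)(C)C(C)(C)C)CCCCCCCBr | intermediate
14 | [(2R,3S)-3-[(1S)-8-bromo-1-(TBSO)octyl]oxiran-2-yl]methanol | BrCCCCCCC[C@H](O[Si](C)(C)C(C)(C)C)[C@H]1O[C@@H]1CO | intermediate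
15 | (2S,3S)-3-[(1S)-8-bromo-1-(TBSO)octyl]oxirane-2-carbaldehyde | BrCCCCCCC[C@H](O[Si](C)(C)C(C)(C)C)[C@H]1O[C@@H]1C=O | intermediate
16 | allylmagnesium bromide | C=CC[Mg]Br | starting material
17 | allylbis[(1R,2S,3R,5R)-2,6,6-trimethylbicyclo[3.1.1]heptan-3-yl]borane (B-allyl-Ipc2 borane from (+)-α-pinene) | C=CCB([C@H]1[C@H](C)[C@H]2C[C@@H](C1)C2(C)C)[C@H]1[C@H](C)[C@H]2C[C@@H](C1)C2(C)C | intermediate
18 | O-diisopinocampheylboryl ether (borinate ester) of 19 | BrCCCCCCC[C@H](O[Si](C)(C)C(C)(C)C)[C@H]1O[C@@H]1[C@@H](OB([C@H]2[C@H](C)[C@H]3C[C@@H](C2)C3(C)C)[C@H]2[C@H](C)[C@H]3C[C@@H](C2)C3(C)C)CC=C | intermediate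
19 | (1S)-1-[(2R,3S)-3-[(1S)-8-bromo-1-(TBSO)octyl]oxiran-2-yl]but-3-en-1-ol | BrCCCCCCC[C@H](O[Si](C)(C)C(C)(C)C)[C@H]1O[C@@H]1[C@@H](O)CC=C | intermediate
20 | (2S,3S)-2-[(1S)-8-bromo-1-(TBSO)octyl]-3-[(1S)-1-(TBSO)but-3-en-1-yl]oxirane | BrCCCCCCC[C@H](O[Si](C)(C)C(C)(C)C)[C@H]1O[C@@H]1[C@@H](O[Si](C)(C)C(C)(C)C)CC=C | intermediate
21 | secondary ozonide of 20 (3-substituted 1,2,4-trioxolane in place of the vinyl group; configuration at the new ring carbon undefined) | BrCCCCCCC[C@H](O[Si](C)(C)C(C)(C)C)[C@H]1O[C@@H]1[C@@H](O[Si](C)(C)C(C)(C)C)CC1OCOO1 | intermediate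
22 | (3S)-3-[(2S,3S)-3-[(1S)-8-bromo-1-(TBSO)octyl]oxiran-2-yl]-3-(TBSO)propanal | BrCCCCCCC[C@H](O[Si](C)(C)C(C)(C)C)[C@H]1O[C@@H]1[C@@H](O[Si](C)(C)C(C)(C)C)CC=O | intermediate
23 | (2R)-hept-6-en-2-yl (2Z,5S)-5-[(2S,3S)-3-[(1S)-8-bromo-1-(TBSO)octyl]oxiran-2-yl]-5-(TBSO)pent-2-enoate | BrCCCCCCC[C@H](O[Si](C)(C)C(C)(C)C)[C@H]1O[C@@H]1[C@@H](O[Si](C)(C)C(C)(C)C)C/C=C\C(=O)O[C@H](C)CCCC=C | intermediate
24 | (2R)-7-(9-borabicyclo[3.3.1]nonan-9-yl)heptan-2-yl (2Z,5S)-5-[(2S,3S)-3-[(1S)-8-bromo-1-(TBSO)octyl]oxiran-2-yl]-5-(TBSO)pent-2-enoate | BrCCCCCCC[C@H](O[Si](C)(C)C(C)(C)C)[C@H]1O[C@@H]1[C@@H](O[Si](C)(C)C(C)(C)C)C/C=C\C(=O)O[C@H](C)CCCCCB1C2CCCC1CCC2 | intermediate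
25 | (1S,2S,4Z,8R,21S,22S)-2,21-bis(TBSO)-8-methyl-7,23-dioxabicyclo[20.1.0]tricos-4-en-6-one (5,8-bis-O-TBS-CIML C) | C[C@@H]1CCCCCCCCCCCC[C@H](O[Si](C)(C)C(C)(C)C)[C@H]2O[C@@H]2[C@@H](O[Si](C)(C)C(C)(C)C)C/C=C\C(=O)O1 | intermediate
26 | CIML C, (1R,2S,4Z,8R,21S,22R)-2,21-dihydroxy-8-methyl-7,23-dioxabicyclo[20.1.0]tricos-4-en-6-one | C[C@@H]1CCCCCCCCCCCC[C@H](O)[C@H]2O[C@@H]2[C@@H](O)C/C=C\C(=O)O1 | target

**Summary**

Total step count: 15. Longest linear sequence: 13 steps (6 → 26, steps 3–15).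

Steps most likely to fail:

1. Step 14 (proposed new method). Transmetalation across the long chain may be slower than β-hydride elimination or protodebromination of the alkylpalladium intermediate, intermolecular coupling may give oligomers, and free phosphine or a palladium hydride may isomerise the Z-enoate. The fallback uses known chemistry: C15–C16 is made by the established intermolecular form of the same coupling before any conjugated ester is present, and the ring is then closed by a Z-selective intramolecular Horner–Wadsworth–Emmons reaction. It sets out from 3 and 20 and comes back at 25. Alcohol 3 would be treated with 9-BBN-H (2 equiv, the first consumed by the hydroxyl group) in THF to give 9-{[(2R)-7-(9-borabicyclo[3.3.1]nonan-9-yl)heptan-2-yl]oxy}-9-borabicyclo[3.3.1]nonane F1. Coupling of this with bromide 20 under Pd(OAc)2/PCy3/K3PO4·H2O in THF at rt should give, after hydrolysis of the O–B bond on work-up, (2R,15S)-15-(TBSO)-15-[(2S,3S)-3-[(1S)-1-(TBSO)but-3-en-1-yl]oxiran-2-yl]pentadecan-2-ol F2. Steglich esterification with 4 (DCC, DMAP) would give (2R,15S)-15-(TBSO)-15-[(2S,3S)-3-[(1S)-1-(TBSO)but-3-en-1-yl]oxiran-2-yl]pentadecan-2-yl [bis(2,2,2-trifluoroethoxy)phosphoryl]acetate F3. Ozonolysis (O3, then PPh3) would pass through the 1,2,4-trioxolane F4 to (2R,15S)-15-(TBSO)-15-[(2S,3S)-3-[(1S)-1-(TBSO)-3-oxopropyl]oxiran-2-yl]pentadecan-2-yl [bis(2,2,2-trifluoroethoxy)phosphoryl]acetate F5. Slow addition of this to KN(SiMe3)2/18-crown-6 in THF at −78 °C at high dilution (Still–Gennari macrocyclisation) should give 25.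

2. Step 10. Facial selectivity may be poor, because reagent control must override the intrinsic erythro preference of the α,β-epoxy aldehyde; the aldehyde may also epimerise or its oxirane open before it is consumed. The fallback runs the matched addition and then inverts C5. It sets out from 15 and comes back at 19. (+)-Ipc2BOMe and 16 would give allylbis[(1S,2R,3S,5S)-2,6,6-trimethylbicyclo[3.1.1]heptan-3-yl]borane F6, which should add to 15 in the matched sense to give the O-diisopinocampheylboryl ether of the (1R)-alcohol F7 and, after buffered H2O2 work-up, (1R)-1-[(2R,3S)-3-[(1S)-8-bromo-1-(TBSO)octyl]oxiran-2-yl]but-3-en-1-ol F8. Mitsunobu inversion (4-nitrobenzoic acid, PPh3, diisopropyl azodicarboxylate, toluene, 0 °C) would give (1S)-1-[(2R,3S)-3-[(1S)-8-bromo-1-(TBSO)octyl]oxiran-2-yl]but-3-en-1-yl 4-nitrobenzoate F9, and brief methanolysis (K2CO3, MeOH, 0 °C) should release 19.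

3. Step 8. Double diastereoselection may work against the tartrate if the C8 silyloxy stereocentre opposes the reagent-controlled face, and the titanium Lewis acid may open the product oxirane or cause it to migrate. The fallback replaces the titanium-mediated epoxidation of the alcohol by iminium/enamine organocatalysis at the aldehyde oxidation level. It sets out from 13 and comes back at 15, making step 9 unnecessary. Oxidation of 13 with MnO2 in CH2Cl2 would give (2E,4S)-11-bromo-4-(TBSO)undec-2-enal F10. Epoxidation with aqueous H2O2 and (S)-2-{bis[3,5-bis(trifluoromethyl)phenyl][(trimethylsilyl)oxy]methyl}pyrrolidine (10 mol %) in CH2Cl2 at rt (conjugate addition of hydroperoxide to the iminium ion, then ring closure of the enamine; the catalyst enantiomer is the one expected to convert (E)-hex-2-enal into (2S,3R)-3-propyloxirane-2-carbaldehyde) should give 15 directly.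

Further compounds
F1 | step 14 | 9-{[(2R)-7-(9-borabicyclo[3.3.1]nonan-9-yl)heptan-2-yl]oxy}-9-borabicyclo[3.3.1]nonane | C[C@@H](OB1C2CCCC1CCC2)CCCCCB1C2CCCC1CCC2
F2 | step 14 | (2R,15S)-15-(TBSO)-15-[(2S,3S)-3-[(1S)-1-(TBSO)but-3-en-1-yl]oxiran-2-yl]pentadecan-2-ol | C[C@@H](O)CCCCCCCCCCCC[C@H](O[Si](C)(C)C(C)(C)C)[C@H]1O[C@@H]1[C@@H](O[Si](C)(C)C(C)(C)C)CC=C
F3 | step 14 | (2R,15S)-15-(TBSO)-15-[(2S,3S)-3-[(1S)-1-(TBSO)but-3-en-1-yl]oxiran-2-yl]pentadecan-2-yl [bis(2,2,2-trifluoroethoxy)phosphoryl]acetate | C[C@@H](OC(=O)CP(=O)(OCC(F)(F)F)OCC(F)(F)F)CCCCCCCCCCCC[C@H](O[Si](C)(C)C(C)(C)C)[C@H]1O[C@@H]1[C@@H](O[Si](C)(C)C(C)(C)C)CC=C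
F4 | step 14 | 1,2,4-trioxolane (secondary ozonide) of F3 at the former vinyl group | C[C@@H](OC(=O)CP(=O)(OCC(F)(F)F)OCC(F)(F)F)CCCCCCCCCCCC[C@H](O[Si](C)(C)C(C)(C)C)[C@H]1O[C@@H]1[C@@H](O[Si](C)(C)C(C)(C)C)CC1OCOO1
F5 | step 14 | (2R,15S)-15-(TBSO)-15-[(2S,3S)-3-[(1S)-1-(TBSO)-3-oxopropyl]oxiran-2-yl]pentadecan-2-yl [bis(2,2,2-trifluoroethoxy)phosphoryl]acetate | C[C@@H](OC(=O)CP(=O)(OCC(F)(F)F)OCC(F)(F)F)CCCCCCCCCCCC[C@H](O[Si](C)(C)C(C)(C)C)[C@H]1O[C@@H]1[C@@H](O[Si](C)(C)C(C)(C)C)CC=O
F6 | step 10 | allylbis[(1S,2R,3S,5S)-2,6,6-trimethylbicyclo[3.1.1]heptan-3-yl]borane | C=CCB([C@@H]1[C@@H](C)[C@@H]2C[C@H](C1)C2(C)C)[C@@H]1[C@@H](C)[C@@H]2C[C@H](C1)C2(C)C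
F7 | step 10 | O-diisopinocampheylboryl ether of the (1R)-alcohol F8 | BrCCCCCCC[C@H](O[Si](C)(C)C(C)(C)C)[C@H]1O[C@@H]1[C@H](OB([C@@H]2[C@@H](C)[C@@H]3C[C@H](C2)C3(C)C)[C@@H]2[C@@H](C)[C@@H]3C[C@H](C2)C3(C)C)CC=C
F8 | step 10 | (1R)-1-[(2R,3S)-3-[(1S)-8-bromo-1-(TBSO)octyl]oxiran-2-yl]but-3-en-1-ol | BrCCCCCCC[C@H](O[Si](C)(C)C(C)(C)C)[C@H]1O[C@@H]1[C@H](O)CC=C
F9 | step 10 | (1S)-1-[(2R,3S)-3-[(1S)-8-bromo-1-(TBSO)octyl]oxiran-2-yl]but-3-en-1-yl 4-nitrobenzoate | BrCCCCCCC[C@H](O[Si](C)(C)C(C)(C)C)[C@H]1O[C@@H]1[C@@H](OC(=O)c1ccc(cc1)[N+](=O)[O-])CC=C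
F10 | step 8 | (2E,4S)-11-bromo-4-(TBSO)undec-2-enal | O=C/C=C/[C@@H](O[Si](C)(C)C(C)(C)C)CCCCCCCBr
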